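## Retrosynthetic overview

1. Numbering used throughout: C1 = CH bearing isopropenyl, C2, C3 (=CH), C4 (lactone α-carbon), C5, C6 (CH–O), C7, C8 (CH–CO2Me), C9 (C=O), C10, C11 (C=O), C12/C13 (epoxide), C14; C18 = lactone C=O, C19 = ester C=O, C20 = CH3 on C12.
2. The last disconnection is C7–C8 of the 14-membered ring: seco-iodide 20 is closed by C-alkylation of its 3,5-diketo ester dianion. The enabling feature is that C8 lies between the C19 ester and the C9–C10–C11 1,3-diketone, so the first deprotonation (C10) masks the diketone as its enolate and the second (C8) creates the only reactive carbanion; C7 is a primary CH2–I on C6 of the preformed α-alkylidene butyrolactone ring (O–C18–C4–C5–C6).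
3. C3=C4 comes from a Horner–Wadsworth–Emmons union of aldehyde 12 with phosphono-lactone 19 (C6 from (R)-benzyl glycidyl ether); C10–C11 comes from Claisen acylation of the methyl acetoacetate dianion.
4. C1, C12, C13, C20 and the cis-epoxide come from (S)-carvone. Its six-membered ring is a temporary ring (its C11–C2 bond is not in the target) that directs the epoxidation anti to isopropenyl and is then cut by α'-hydroxylation and Pb(OAc)4 cleavage; C3 is added by Wittig homologation.
5. Order of ring formation: epoxide (on the carvone ring) → carvone ring cleaved → butyrolactone (fragment 19) → 14-membered carbocycle (last step).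

Key step: step 11

Remark (assumption): C8 is the α-carbon of a β-keto ester and is configurationally labile, so the 8S configuration of the target is assumed to be the thermodynamically preferred one in the macrocycle and to be reached by equilibration. Compounds 11, 12, 20 and 23 are drawn as triketo tautomers although they should be largely enolised.

## Route

Step 1
Reactants: 1 (S)-(+)-carvone
Product: 2 trans-carvone oxide
Conditions: 30% aq. H2O2, NaOH (0.2 equiv), MeOH, 0 °C
Reagents that add atoms: hydrogen peroxide, OO
Why: Weitz–Scheffer nucleophilic epoxidation, in which hydroperoxide adds to C13 of the enone from the face anti to the C1 isopropenyl group, so that the cis-fused C12/C13 epoxide is set trans to isopropenyl, which is the relative configuration of the target (12S,13S against 1R).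

Step 2
Reactants: 2 trans-carvone oxide
Product: 4 α'-hydroxy epoxy ketone (C2 epimers), via potassium enolate 3 (not isolated)
Conditions: KN(SiMe3)2, THF, −78 °C; 2-(phenylsulfonyl)-3-phenyloxaziridine, −78 °C; aq. NH4Cl
Reagents that add atoms: 2-(phenylsulfonyl)-3-phenyloxaziridine, O=S(=O)(c1ccccc1)N1OC1c1ccccc1
Why: enolate hydroxylation with an N-sulfonyloxaziridine, where enolisation can only occur toward C2 because C12 is quaternary, and the configuration of the new carbinol is irrelevant because this carbon loses its oxygen stereocenter in step 3.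

Step 3
Reactants: 4 α'-hydroxy epoxy ketone
Product: 5 aldehyde ester
Conditions: Pb(OAc)4, MeOH/PhMe 1:1, 0 °C
Reagents that add atoms: methanol, CO
Why: Criegee-type cleavage of the α-ketol by Pb(OAc)4 in methanol cuts the C11–C2 bond of the temporary ring to give the C11 methyl ester and the C2 aldehyde under non-basic conditions that leave C1, C12 and C13 untouched.

Step 4
Reactants: 5 aldehyde ester; 6 (methoxymethyl)triphenylphosphonium chloride
Product: 8 enol ether ester (E/Z mixture), via methoxymethylene ylide 7 (not isolated)
Conditions: 6, KN(SiMe3)2, THF, 0 °C; then 5, −78 to 0 °C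
Reagents that add atoms: none
Why: Wittig methoxymethylenation adds C3 and keeps it masked as an enol ether, with the aldehyde added at −78 °C so that olefination should outrun enolisation and C1 keeps its configuration; the E/Z ratio is irrelevant.

Step 5
Reactants: 8 enol ether ester; 9 methyl acetoacetate
Product: 11 3,5-diketo ester enol ether, via sodium lithium dianion 10 (not isolated)
Conditions: 9 (3 equiv), NaH then n-BuLi, THF, 0 °C; then 8, −78 to 0 °C; AcOH
Reagents that add atoms: none
Why: Claisen acylation of the acetoacetate dianion at its terminal carbon by the non-enolisable glycidic ester installs C8–C10 and C19 in one step; the acylating carbon has no α-hydrogen, so no stereocenter is at risk.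

Step 6
Reactants: 11 3,5-diketo ester enol ether
Product: 12 aldehyde
Conditions: 0.5 M aq. (CO2H)2, THF, 20 °C
Reagents that add atoms: water, O
Why: mild acid hydrolysis of the methyl enol ether (protonation at C2, hydration at C3) frees the C3 aldehyde, while the α,β-epoxy ketone is deactivated toward acid-induced opening by its carbonyl group.

Step 7
Reactants: 13 triethyl phosphonoacetate; 14 (R)-benzyl glycidyl ether
Product: 17 benzyloxymethyl phosphono-lactone (C4 epimers), via sodium phosphonoacetate carbanion 15 (not isolated), via ring-opened sodium alkoxide 16 (not isolated)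
Conditions: NaOEt, EtOH, 80 °C; AcOH
Reagents that add atoms: none
Why: classical epoxide–active-methylene lactone annulation, in which the carbanion opens the epoxide by SN2 attack at the terminal CH2 (future C5) and the alkoxide closes the γ-lactone by 5-exo-trig acyl substitution; the C6–O bond is never broken, so C6 keeps the configuration of 14.

Step 8
Reactants: 17 benzyloxymethyl phosphono-lactone
Product: 18 hydroxymethyl phosphono-lactone
Conditions: H2 (1 atm), Pd/C, EtOH, 20 °C
Reagents that add atoms: none
Why: hydrogenolysis of the benzyl ether, with no other reducible group present.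

Step 9
Reactants: 18 hydroxymethyl phosphono-lactone
Product: 19 iodomethyl phosphono-lactone
Conditions: I2, PPh3, imidazole, CH2Cl2, 0 to 20 °C
Reagents that add atoms: iodine, II
Why: Appel-type iodination of the primary alcohol by SN2 at C7, which does not touch C6.

Step 10
Reactants: 12 aldehyde; 19 iodomethyl phosphono-lactone
Product: 20 seco-iodide
Conditions: LiCl, DBU, MeCN, 0 °C
Reagents that add atoms: none
Why: Horner–Wadsworth–Emmons olefination under Masamune–Roush conditions forms C3=C4, and α-phosphono-γ-butyrolactones should give mainly the (E)-alkylidene lactone (C2 anti to C18); the lithium-chelated diketo ester enolate is a spectator and any Z isomer is removed by chromatography.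

Step 11
Reactants: 20 seco-iodide
Product: 23 target CNP0108136.1, via disodium dianion 21 (not isolated), via macrocyclic sodium diketonate 22 (not isolated)
Conditions: NaN(SiMe3)2 (2.2 equiv), THF/DMPU 10:1, 2 mM, −78 to 0 °C; AcOH; C8 equilibrates on silica gel
Reagents that add atoms: none
Why: Proposed new method: NaN(SiMe3)2 removes first a C10 proton (1,3-diketone) and then a C8 proton (ester α-carbon), giving dianion 21 in which C10 is locked in the sodium diketonate while C8 is an ester-enolate-type carbanion that displaces iodide at C7 by SN2. The closest known reaction types are the γ-alkylation of β-keto ester dianions, the alkylation of 1,3,5-tricarbonyl polyanions at the last-formed carbanion, and macrocyclising C-alkylations of ω-halo β-keto esters; what is new is their use on a 3,5-diketo ester to close a macrocycle. The ring closed is the 14-membered carbocycle in a 14-exo-tet mode at high dilution; the lactone, the epoxide and C1, C6, C12 and C13 are spectators. The only new stereocenter, C8, is the acidic methine of the β-keto ester and is set under thermodynamic control by enolisation after the quench (assumed to favour 8S, see the remark). The step needs C8- over C10- and O-alkylation and SN2 at C7 over acyl attack at C18: the order of acidity (C10 before C8) makes C8 the most nucleophilic site and leaves the more stable diketonate 22 behind, and attack at C18 would need a 12-membered transition ring onto a conjugated, less electrophilic lactone. No protecting group is present, so the ring closure should deliver the target directly.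

## Compound list

1 | (S)-(+)-carvone, (5S)-2-methyl-5-(prop-1-en-2-yl)cyclohex-2-en-1-one | C=C(C)[C@@H]1CC(=O)C(C)=CC1 | starting material
2 | trans-carvone oxide, (1S,4S,6S)-1-methyl-4-(prop-1-en-2-yl)-7-oxabicyclo[4.1.0]heptan-2-one (epoxide anti to isopropenyl) | C=C(C)[C@@H]1CC(=O)[C@@]2(C)O[C@H]2C1 | intermediate
3 | potassium enolate of 2, enolised toward C3 of the bicycle (C2 of the target) | [K+].C=C(C)[C@@H]1C=C([O-])[C@@]2(C)O[C@H]2C1 | intermediate (not isolated)
4 | α'-hydroxy epoxy ketone, (1S,4R,6S)-3-hydroxy-1-methyl-4-(prop-1-en-2-yl)-7-oxabicyclo[4.1.0]heptan-2-one, same spatial arrangement at C1, C4 and C6 as in 2, C3 epimers | C=C(C)[C@@H]1C(O)C(=O)[C@@]2(C)O[C@H]2C1 | intermediate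
5 | methyl (2S,3S)-3-[(2R)-2-formyl-3-methylbut-3-en-1-yl]-2-methyloxirane-2-carboxylate | C=C(C)[C@H](C=O)C[C@@H]1O[C@]1(C)C(=O)OC | intermediate
6 | (methoxymethyl)triphenylphosphonium chloride | COC[P+](c1ccccc1)(c1ccccc1)c1ccccc1.[Cl-] | starting material
7 | (methoxymethylene)triphenylphosphorane | COC=P(c1ccccc1)(c1ccccc1)c1ccccc1 | intermediate (not isolated)
8 | methyl (2S,3S)-3-[(2S)-2-(2-methoxyethenyl)-3-methylbut-3-en-1-yl]-2-methyloxirane-2-carboxylate, E/Z mixture at the enol ether | C=C(C)[C@H](C=COC)C[C@@H]1O[C@]1(C)C(=O)OC | intermediate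
9 | methyl acetoacetate (methyl 3-oxobutanoate) | CC(=O)CC(=O)OC | starting material
10 | sodium lithium dianion of methyl acetoacetate | [Li+].[Na+].C=C([O-])C=C([O-])OC | intermediate (not isolated)
11 | methyl 5-[(2S,3S)-3-[(2S)-2-(2-methoxyethenyl)-3-methylbut-3-en-1-yl]-2-methyloxiran-2-yl]-3,5-dioxopentanoate | C=C(C)[C@H](C=COC)C[C@@H]1O[C@]1(C)C(=O)CC(=O)CC(=O)OC | intermediate
12 | methyl 5-[(2S,3S)-2-methyl-3-[(2S)-3-methyl-2-(2-oxoethyl)but-3-en-1-yl]oxiran-2-yl]-3,5-dioxopentanoate | C=C(C)[C@H](CC=O)C[C@@H]1O[C@]1(C)C(=O)CC(=O)CC(=O)OC | intermediate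
13 | triethyl phosphonoacetate | CCOC(=O)CP(=O)(OCC)OCC | starting material
14 | (R)-benzyl glycidyl ether, (2R)-2-[(benzyloxy)methyl]oxirane | C1O[C@H]1COCc1ccccc1 | starting material
15 | sodium salt (carbanion) of triethyl phosphonoacetate | [Na+].CCOC(=O)[CH-]P(=O)(OCC)OCC | intermediate (not isolated)
16 | sodium alkoxide of ethyl 5-(benzyloxy)-2-(diethoxyphosphoryl)-4-hydroxypentanoate, carbinol carbon configured as C6 of 17 | [Na+].CCOC(=O)C(C[C@H](COCc1ccccc1)[O-])P(=O)(OCC)OCC | intermediate (not isolated)
17 | diethyl [(5R)-5-[(benzyloxy)methyl]-2-oxooxolan-3-yl]phosphonate, C3 epimers | CCOP(=O)(OCC)C1C[C@H](COCc2ccccc2)OC1=O | intermediate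
18 | diethyl [(5R)-5-(hydroxymethyl)-2-oxooxolan-3-yl]phosphonate, C3 epimers | CCOP(=O)(OCC)C1C[C@H](CO)OC1=O | intermediate
19 | diethyl [(5R)-5-(iodomethyl)-2-oxooxolan-3-yl]phosphonate, C3 epimers | CCOP(=O)(OCC)C1C[C@H](CI)OC1=O | intermediate
20 | seco-iodide: methyl 3,5-dioxopentanoate whose C5 carries the (2S,3S)-2-methyloxiran-2-yl unit; the oxirane C3 bears CH2–CH(isopropenyl)–CH2–CH= ending in the (E)-3-ylidene-(5R)-5-(iodomethyl)oxolan-2-one; C1, C6, C12, C13 as in the target | C=C(C)[C@H](C/C=C1\C[C@H](CI)OC1=O)C[C@@H]2O[C@]2(C)C(=O)CC(=O)CC(=O)OC | intermediate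
21 | disodium C8,C10-dianion of 20 | [Na+].[Na+].C=C(C)[C@H](C/C=C1\C[C@H](CI)OC1=O)C[C@@H]2O[C@]2(C)C([O-])=CC([O-])=CC(=O)OC | intermediate (not isolated)
22 | sodium C9–C11 diketonate of the macrocycle, C8 not yet fixed | [Na+].C=C(C)[C@@H]1C/C=C2\C[C@H](CC(C(=O)OC)C(=O)C=C([O-])[C@@]3(C)O[C@H]3C1)OC2=O | intermediate (not isolated)
23 | CNP0108136.1, (1R,3E,6S,8S,12S,13S) in the numbering above | C=C(C)[C@@H]1C/C=C2\C[C@H](C[C@H](C(=O)OC)C(=O)CC(=O)[C@@]3(C)O[C@H]3C1)OC2=O | target

## Step count, risks and fallbacks

Total step count: 11. Longest linear sequence: 8 steps (steps 1–6, 10 and 11, from (S)-carvone).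

Steps most likely to fail:

1. Step 11 (carries the label). What may go wrong: the C8 carbanion of the dianion may add to the lactone carbonyl C18 or act as a base, or ring closure may be outrun by intermolecular alkylation, so that the 14-membered ring does not form. The fallback uses known chemistry, the macrocyclising C-alkylation of a simple β-keto ester monoanion, with C11 carried as a silyl-protected alcohol so that only C8 is acidic. It sets out from 8 and comes back to the route at 23. Reduction of 8 with i-Bu2AlH (CH2Cl2, −78 °C) should give the epoxy aldehyde F1. Aldol addition of dianion 10 (THF, −78 °C) should give the δ-hydroxy-β-keto ester F2 (C11 epimers, both usable). TBSOTf and 2,6-lutidine should give the silyl ether F3, and PPTS in wet acetone the aldehyde F4. Horner–Wadsworth–Emmons reaction with 19 (LiCl, DBU, MeCN) should give the silyl-protected seco-iodide F5. Cs2CO3 in MeCN (2 mM, 60 °C) should close the macrocyclic β-keto ester F6 by alkylation at C8. HF·pyridine should give the alcohol F7, and Dess–Martin periodinane (NaHCO3, CH2Cl2) then oxidises C11–OH to reach 23.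

2. Step 5. What may go wrong: acyl substitution at the hindered glycidic ester may be slow, so that proton transfer or opening of the epoxide by the dianion takes over. The fallback builds the C10–C11 bond at the aldehyde oxidation level and oxidises afterwards. It sets out from 8 and comes back at 11. i-Bu2AlH (CH2Cl2, −78 °C) should give the epoxy aldehyde F8 (same structure as F1), dianion 10 should add to it to give the δ-hydroxy-β-keto ester F9 (same structure as F2), and Dess–Martin periodinane should oxidise the β-hydroxy ketone to the 3,5-diketo ester 11.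

3. Step 4. What may go wrong: the basic ylide may enolise the α-isopropenyl aldehyde, causing epimerisation at C1 or migration of the isopropenyl double bond into conjugation. The fallback replaces the Wittig reaction by a non-basic methylenation followed by anti-Markovnikov hydration. It sets out from 5 and comes back at 12. CH2I2, Zn and Ti(OiPr)4 in THF should give the diene ester F10. Hydroboration of the monosubstituted vinyl group with disiamylborane, then NaBO3·4H2O, should give the primary alcohol F11, and Dess–Martin periodinane the aldehyde F12. HC(OMe)3, PPTS and MeOH should give the dimethyl acetal F13. Claisen acylation of dianion 10 as in step 5 should give the diketo ester acetal F14, and PPTS in wet acetone then frees the aldehyde 12.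

Further compounds

F1 | step 11 | (2S,3S)-3-[(2S)-2-(2-methoxyethenyl)-3-methylbut-3-en-1-yl]-2-methyloxirane-2-carbaldehyde | C=C(C)[C@H](C=COC)C[C@@H]1O[C@]1(C)C=O
F2 | step 11 | methyl 5-hydroxy-5-[(2R,3S)-3-[(2S)-2-(2-methoxyethenyl)-3-methylbut-3-en-1-yl]-2-methyloxiran-2-yl]-3-oxopentanoate, C5 epimers | C=C(C)[C@H](C=COC)C[C@@H]1O[C@]1(C)C(O)CC(=O)CC(=O)OC
F3 | step 11 | tert-butyldimethylsilyl ether of F2 | C=C(C)[C@H](C=COC)C[C@@H]1O[C@]1(C)C(O[Si](C)(C)C(C)(C)C)CC(=O)CC(=O)OC
F4 | step 11 | aldehyde from F3 (2-oxoethyl in place of 2-methoxyethenyl) | C=C(C)[C@H](CC=O)C[C@@H]1O[C@]1(C)C(O[Si](C)(C)C(C)(C)C)CC(=O)CC(=O)OC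
F5 | step 11 | seco-iodide with C11–OTBS in place of the C11 ketone of 20 | C=C(C)[C@H](C/C=C1\C[C@H](CI)OC1=O)C[C@@H]2O[C@]2(C)C(O[Si](C)(C)C(C)(C)C)CC(=O)CC(=O)OC
F6 | step 11 | macrocycle with C11–OTBS in place of the C11 ketone of 23, C8 and C11 epimers | C=C(C)[C@@H]1C/C=C2\C[C@H](CC(C(=O)OC)C(=O)CC(O[Si](C)(C)C(C)(C)C)[C@@]3(C)O[C@H]3C1)OC2=O
F7 | step 11 | macrocyclic C11 alcohol, C8 and C11 epimers | C=C(C)[C@@H]1C/C=C2\C[C@H](CC(C(=O)OC)C(=O)CC(O)[C@@]3(C)O[C@H]3C1)OC2=O
F8 | step 5 | (2S,3S)-3-[(2S)-2-(2-methoxyethenyl)-3-methylbut-3-en-1-yl]-2-methyloxirane-2-carbaldehyde | C=C(C)[C@H](C=COC)C[C@@H]1O[C@]1(C)C=O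
F9 | step 5 | methyl 5-hydroxy-5-[(2R,3S)-3-[(2S)-2-(2-methoxyethenyl)-3-methylbut-3-en-1-yl]-2-methyloxiran-2-yl]-3-oxopentanoate, C5 epimers | C=C(C)[C@H](C=COC)C[C@@H]1O[C@]1(C)C(O)CC(=O)CC(=O)OC
F10 | step 4 | methyl (2S,3S)-3-(2-ethenyl-3-methylbut-3-en-1-yl)-2-methyloxirane-2-carboxylate, C1 as in 5 | C=C(C)[C@H](C=C)C[C@@H]1O[C@]1(C)C(=O)OC
F11 | step 4 | methyl (2S,3S)-3-[2-(2-hydroxyethyl)-3-methylbut-3-en-1-yl]-2-methyloxirane-2-carboxylate, C1 as in 5 | C=C(C)[C@H](CCO)C[C@@H]1O[C@]1(C)C(=O)OC
F12 | step 4 | methyl (2S,3S)-2-methyl-3-[3-methyl-2-(2-oxoethyl)but-3-en-1-yl]oxirane-2-carboxylate, C1 as in 5 | C=C(C)[C@H](CC=O)C[C@@H]1O[C@]1(C)C(=O)OC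
F13 | step 4 | dimethyl acetal of F12 | C=C(C)[C@H](CC(OC)OC)C[C@@H]1O[C@]1(C)C(=O)OC
F14 | step 4 | dimethyl acetal of aldehyde 12 | C=C(C)[C@H](CC(OC)OC)C[C@@H]1O[C@]1(C)C(=O)CC(=O)CC(=O)OC
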